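**Plan**
- Retrosynthesis: the heptane chain is cut at C6–C7 (the benzylic CH2 of the 4-hydroxy-3-methoxyphenyl ring to the CH2 next to the carbinol) and at C3–C4; the Ar–CH2CH2–C3 arm is traced back to 5-hydroxyvanillin.
- Enabling feature: carbinol C5 lies between two methylenes, C4 (bound to ketone carbon C3) and C6 (bound to benzylic C7). C4–C5(O)–C6 therefore maps onto epichlorohydrin, C3 onto a dithiane carbanion and C7 onto a benzylic Grignard reagent.
- Forward order: 5-hydroxyvanillin → dibenzyl ether → two-carbon homologation → dithiane 6; vanillyl alcohol benzyl ether 7 → chloride 8; then 6, epichlorohydrin 9 and 8 are joined in one flask (C3–C4, temporary oxirane, then C6–C7).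
- Helpers and their removal: the dithiane (umpolung and ketone mask) is hydrolysed, the temporary oxirane is opened in the same flask, and the three benzyl ethers are removed by a final hydrogenolysis.
- Stereochemistry: C5 is the CH of (S)-epichlorohydrin; its C–O bond is never broken, which gives the (R)-carbinol of the target.

Key step: step 6

Remark: compounds 1, 3, 7 and 9 are taken as purchasable; by CIP analysis the stereocentre of the target (C5) is R.

**Step 1**
Reactants: 1 5-hydroxyvanillin (3,4-dihydroxy-5-methoxybenzaldehyde)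
Product: 2 3,4-bis(benzyloxy)-5-methoxybenzaldehyde
Conditions: BnBr (2.3 equiv), K2CO3 (3 equiv), DMF, 60 °C
Reagents that add atoms: benzyl bromide, BrCc1ccccc1
Why: Williamson ether synthesis, in which carbonate deprotonates both phenols and the phenoxides displace bromide, masks the catechol for the organometallic steps with groups that a final hydrogenolysis removes.

**Step 2**
Reactants: 2 3,4-bis(benzyloxy)-5-methoxybenzaldehyde; 3 (triphenylphosphoranylidene)acetaldehyde
Product: 4 (E)-3-[3,4-bis(benzyloxy)-5-methoxyphenyl]prop-2-enal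
Conditions: toluene, 90 °C
Reagents that add atoms: none
Why: Wittig olefination with a stabilised formyl ylide should give the (E)-enal and adds the two carbons that become C2 and C3.

**Step 3**
Reactants: 4 (E)-3-[3,4-bis(benzyloxy)-5-methoxyphenyl]prop-2-enal
Product: 5 3-[3,4-bis(benzyloxy)-5-methoxyphenyl]propanal
Conditions: Hantzsch ester (1.2 equiv), Bn2NH2+ CF3CO2− (10 mol%), THF, rt
Reagents that add atoms: none
Why: Iminium-catalysed transfer hydrogenation (organocatalytic conjugate reduction) delivers hydride from the Hantzsch ester to the β-carbon of the iminium ion, so the C=C bond is reduced while the aldehyde and the benzyl ethers stay intact.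

**Step 4**
Reactants: 5 3-[3,4-bis(benzyloxy)-5-methoxyphenyl]propanal
Product: 6 2-{2-[3,4-bis(benzyloxy)-5-methoxyphenyl]ethyl}-1,3-dithiane
Conditions: HS(CH2)3SH (1.1 equiv), BF3·OEt2 (0.2 equiv), CH2Cl2, 0 °C
Reagents that add atoms: propane-1,3-dithiol, SCCCS
Why: Lewis-acid-catalysed dithioacetalisation (first half of a Corey–Seebach sequence) turns the aldehyde carbon, the future C3, into an acidic dithiane C–H, which masks the ketone and reverses its polarity.

**Step 5**
Reactants: 7 4-(benzyloxy)-3-methoxybenzyl alcohol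
Product: 8 4-(benzyloxy)-3-methoxybenzyl chloride
Conditions: SOCl2 (1.2 equiv), CH2Cl2, 0 °C → rt
Reagents that add atoms: thionyl chloride, O=S(Cl)Cl
Why: Chlorodehydroxylation through the chlorosulfite, fast for an electron-rich benzylic alcohol, should give the precursor of the benzylic organomagnesium reagent.

**Step 6**
Reactants: 6 2-{2-[3,4-bis(benzyloxy)-5-methoxyphenyl]ethyl}-1,3-dithiane; 9 (S)-epichlorohydrin; 8 4-(benzyloxy)-3-methoxybenzyl chloride
Product: 14 (R)-4-[4-(benzyloxy)-3-methoxyphenyl]-1-(2-{2-[3,4-bis(benzyloxy)-5-methoxyphenyl]ethyl}-1,3-dithian-2-yl)butan-2-ol, via 2-lithiodithiane 10 (not isolated), via chloroalkoxide 11 (not isolated), via oxirane 12 (not isolated), via benzylic Grignard reagent 13 (not isolated)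
Conditions: 6, n-BuLi (1.05 equiv), THF, −30 °C; 9 (1.05 equiv), −78 °C → rt; CuI (0.1 equiv), then 13 (1.5 equiv; from 8, Mg, THF, 0 °C, separate flask), −40 → 0 °C; aq NH4Cl
Reagents that add atoms: none
Why: Deprotonation of 6 at the dithiane carbon gives carbanion 10, which opens the ring CH2 of 9 by SN2 attack to form C3–C4; on warming, alkoxide 11 displaces chloride to give oxirane 12, and the cuprate formed from 13 and catalytic CuI opens 12 by SN2 attack at its unsubstituted CH2, forming the C6–C7 bond that joins the guaiacyl half to the rest of the chain. The closest known reaction types are the alkylation of 2-lithio-1,3-dithianes with epichlorohydrin and the copper-catalysed opening of terminal epoxides by Grignard reagents, run here in sequence in one flask as a three-component linchpin coupling. The only ring closed is the temporary oxirane, by 3-exo-tet attack of the C5 alkoxide on the CH2Cl carbon, and it is opened again in the same flask. No stereocentre is created: C5 is the CH of (S)-9 and its C–O bond is never broken, so the configuration of the reagent is carried over unchanged and is named R in 14 only because the CIP ranking of the two methylene arms changes. Two regioselectivities are needed: the carbanion must attack the epoxide CH2 of 9 and not the CH2Cl carbon (that path would give the enantiomer), which ring strain and the poorer leaving ability of chloride at −78 °C should secure, and the benzyl nucleophile must attack the terminal carbon of 12, which the steric difference between CH2 and the substituted CH secures under copper catalysis. The Grignard reagent is added only after 10 has been consumed at low temperature, so that 12 forms when no carbanion is left that could open it.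

**Step 7**
Reactants: 14 (R)-4-[4-(benzyloxy)-3-methoxyphenyl]-1-(2-{2-[3,4-bis(benzyloxy)-5-methoxyphenyl]ethyl}-1,3-dithian-2-yl)butan-2-ol
Product: 15 (R)-1-[3,4-bis(benzyloxy)-5-methoxyphenyl]-7-[4-(benzyloxy)-3-methoxyphenyl]-5-hydroxyheptan-3-one
Conditions: MeI (10 equiv), CaCO3 (5 equiv), MeCN/H2O 9:1, 45 °C
Reagents that add atoms: water, O
Why: Alkylative dithiane hydrolysis (S-methylation, addition of water to the thionium ion, second methylation and collapse) should release the C3 ketone under carbonate-buffered, near-neutral conditions that leave the β-hydroxy ketone, the benzyl ethers and C5 untouched.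

**Step 8**
Reactants: 15 (R)-1-[3,4-bis(benzyloxy)-5-methoxyphenyl]-7-[4-(benzyloxy)-3-methoxyphenyl]-5-hydroxyheptan-3-one
Product: 16 (R)-1-(3,4-dihydroxy-5-methoxyphenyl)-5-hydroxy-7-(4-hydroxy-3-methoxyphenyl)heptan-3-one (target)
Conditions: H2 (1 atm), 10% Pd/C, EtOAc/MeOH, rt
Reagents that add atoms: none
Why: Catalytic hydrogenolysis should cleave the three aryl benzyl ethers, while the dialkyl ketone and the non-benzylic secondary alcohol are not reduced and C5 keeps its (R)-configuration.

**Compound list**
1 | 5-hydroxyvanillin (3,4-dihydroxy-5-methoxybenzaldehyde) | COc1cc(C=O)cc(O)c1O | starting material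
2 | 3,4-bis(benzyloxy)-5-methoxybenzaldehyde | COc1cc(C=O)cc(OCc2ccccc2)c1OCc1ccccc1 | intermediate
3 | (triphenylphosphoranylidene)acetaldehyde | O=CC=P(c1ccccc1)(c1ccccc1)c1ccccc1 | starting material
4 | (E)-3-[3,4-bis(benzyloxy)-5-methoxyphenyl]prop-2-enal | COc1cc(/C=C/C=O)cc(OCc2ccccc2)c1OCc1ccccc1 | intermediate
5 | 3-[3,4-bis(benzyloxy)-5-methoxyphenyl]propanal | COc1cc(CCC=O)cc(OCc2ccccc2)c1OCc1ccccc1 | intermediate
6 | 2-{2-[3,4-bis(benzyloxy)-5-methoxyphenyl]ethyl}-1,3-dithiane | COc1cc(CCC2SCCCS2)cc(OCc2ccccc2)c1OCc1ccccc1 | intermediate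
7 | 4-(benzyloxy)-3-methoxybenzyl alcohol | COc1cc(CO)ccc1OCc1ccccc1 | starting material
8 | 4-(benzyloxy)-3-methoxybenzyl chloride | COc1cc(CCl)ccc1OCc1ccccc1 | intermediate
9 | (S)-epichlorohydrin | ClC[C@@H]1CO1 | starting material
10 | 2-lithio-2-{2-[3,4-bis(benzyloxy)-5-methoxyphenyl]ethyl}-1,3-dithiane | [Li]C1(CCc2cc(OC)c(OCc3ccccc3)c(OCc3ccccc3)c2)SCCCS1 | intermediate
11 | lithium (S)-1-chloro-3-(2-{2-[3,4-bis(benzyloxy)-5-methoxyphenyl]ethyl}-1,3-dithian-2-yl)propan-2-olate | ClC[C@@H](O[Li])CC1(CCc2cc(OC)c(OCc3ccccc3)c(OCc3ccccc3)c2)SCCCS1 | intermediate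
12 | (S)-2-[(2-{2-[3,4-bis(benzyloxy)-5-methoxyphenyl]ethyl}-1,3-dithian-2-yl)methyl]oxirane | C1O[C@H]1CC2(CCc3cc(OC)c(OCc4ccccc4)c(OCc4ccccc4)c3)SCCCS2 | intermediate
13 | [4-(benzyloxy)-3-methoxybenzyl]magnesium chloride | Cl[Mg]Cc1ccc(OCc2ccccc2)c(OC)c1 | intermediate
14 | (R)-4-[4-(benzyloxy)-3-methoxyphenyl]-1-(2-{2-[3,4-bis(benzyloxy)-5-methoxyphenyl]ethyl}-1,3-dithian-2-yl)butan-2-ol | COc1cc(CC[C@@H](O)CC2(CCc3cc(OC)c(OCc4ccccc4)c(OCc4ccccc4)c3)SCCCS2)ccc1OCc1ccccc1 | intermediate
15 | (R)-1-[3,4-bis(benzyloxy)-5-methoxyphenyl]-7-[4-(benzyloxy)-3-methoxyphenyl]-5-hydroxyheptan-3-one | COc1cc(CC[C@@H](O)CC(=O)CCc2cc(OC)c(OCc3ccccc3)c(OCc3ccccc3)c2)ccc1OCc1ccccc1 | intermediate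
16 | (R)-1-(3,4-dihydroxy-5-methoxyphenyl)-5-hydroxy-7-(4-hydroxy-3-methoxyphenyl)heptan-3-one | COc1cc(CC[C@@H](O)CC(=O)CCc2cc(O)c(O)c(OC)c2)ccc1O | target

**Summary**
Total step count: 8. Longest linear sequence: 7 steps (1, 2, 3, 4, 6, 7, 8, from 5-hydroxyvanillin).

Steps most likely to fail:

Step 6. Several processes could spoil the one-flask union: n-BuLi may metalate a benzyl ether CH2 of 6 in competition with the dithiane C–H, the benzylic chloride may homocouple (Wurtz) while the Grignard reagent forms, the carbanion may displace chloride of 9 directly and erode the enantiomeric purity, and the oxirane may close incompletely before the cuprate is added. Fallback: the order of the two bond formations is reversed and the epoxide is isolated. Setting out from 8, Grignard reagent 13 would be added to (R)-epichlorohydrin with catalytic CuI in THF at −40 °C to give (R)-1-chloro-4-[4-(benzyloxy)-3-methoxyphenyl]butan-2-ol F1. Closure with NaOH should give (R)-2-{2-[4-(benzyloxy)-3-methoxyphenyl]ethyl}oxirane F2, which can be purified and checked for enantiomeric purity. Carbanion 10, made from 6 as before, would then open F2 at its terminal carbon (THF, −30 → 0 °C), and the route is rejoined at 14.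

Step 7. S-Methylation at the hindered 2,2-dialkyl dithiane may be slow, and on prolonged heating the β-hydroxy ketone could lose water to the enone or undergo retro-aldol cleavage. Fallback: the carbinol is masked and the dithiane is removed oxidatively in the cold. Setting out from 14, TESCl and imidazole in DMF should give (R)-triethylsilyl ether F3. Iodine and NaHCO3 in acetone/water at 0 °C should then give (R)-1-[3,4-bis(benzyloxy)-5-methoxyphenyl]-7-[4-(benzyloxy)-3-methoxyphenyl]-5-(triethylsilyloxy)heptan-3-one F4. AcOH/THF/H2O at rt removes the silyl group, and the route is rejoined at 15.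

Step 2. The electron-rich aldehyde may react slowly, and the product enal may be olefinated a second time to the dienal. Fallback: the two carbons are added at the ester oxidation level. Setting out from 2, Horner–Wadsworth–Emmons reaction with triethyl phosphonoacetate and NaH in THF should give ethyl (E)-3-[3,4-bis(benzyloxy)-5-methoxyphenyl]prop-2-enoate F5. Conjugate reduction with NaBH4 and NiCl2·6H2O in EtOH at 0 °C should give ethyl 3-[3,4-bis(benzyloxy)-5-methoxyphenyl]propanoate F6. DIBAL-H in toluene at −78 °C then gives the aldehyde, and the route is rejoined at 5 (steps 2 and 3 are bypassed).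

**Further compounds**
F1 | step 6 | (R)-1-chloro-4-[4-(benzyloxy)-3-methoxyphenyl]butan-2-ol | ClC[C@H](O)CCc1ccc(OCc2ccccc2)c(OC)c1
F2 | step 6 | (R)-2-{2-[4-(benzyloxy)-3-methoxyphenyl]ethyl}oxirane | C1O[C@@H]1CCc1ccc(OCc2ccccc2)c(OC)c1
F3 | step 7 | (R)-{4-[4-(benzyloxy)-3-methoxyphenyl]-1-(2-{2-[3,4-bis(benzyloxy)-5-methoxyphenyl]ethyl}-1,3-dithian-2-yl)butan-2-yloxy}triethylsilane | COc1cc(CC[C@@H](O[Si](CC)(CC)CC)CC2(CCc3cc(OC)c(OCc4ccccc4)c(OCc4ccccc4)c3)SCCCS2)ccc1OCc1ccccc1
F4 | step 7 | (R)-1-[3,4-bis(benzyloxy)-5-methoxyphenyl]-7-[4-(benzyloxy)-3-methoxyphenyl]-5-(triethylsilyloxy)heptan-3-one | COc1cc(CC[C@@H](O[Si](CC)(CC)CC)CC(=O)CCc2cc(OC)c(OCc3ccccc3)c(OCc3ccccc3)c2)ccc1OCc1ccccc1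
F5 | step 2 | ethyl (E)-3-[3,4-bis(benzyloxy)-5-methoxyphenyl]prop-2-enoate | CCOC(=O)/C=C/c1cc(OC)c(OCc2ccccc2)c(OCc2ccccc2)c1
F6 | step 2 | ethyl 3-[3,4-bis(benzyloxy)-5-methoxyphenyl]propanoate | CCOC(=O)CCc1cc(OC)c(OCc2ccccc2)c(OCc2ccccc2)c1
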